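The stereocentres C9a and C4a are adjacent, fully substituted, and shared by the dihydrofuran, indoline and piperidine rings. Deleting the piperidine atoms C1, N2, C3 and C4 leaves a planar, achiral benzofuro[3,2-b]indole whose aromatic C9a=C4a bond carries both future centres. The route exploits this feature: a cationic 2-azadiene (N-formyl-N-vinyl methyleneiminium), paired with a chiral anion, adds across that bond of the bis-N-tosyl pentacycle 11. One operation forms C1–C9a and C4–C4a, closes the piperidine and sets both quaternary centres. Pentacycle 11 comes from Sonogashira/cycloisomerisation and Cadogan chemistry; reduction, detosylation and a Mannich reaction finish the target.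

Key step: step 10

Remarks
- Locants: the core is numbered as a β-carboline (C1, N2, C3, C4, C4a, C9a, N9); the methoxyindole carries primed indole locants. "Flat pentacycle" means the fully aromatic 7'-methoxyindole-fused benzofuro[3,2-b]indole (O5'–C4a=C9a–C4'). "Hexacycle" means the same skeleton with the piperidine C9a–C1–N2–C3–C4–C4a added and no substituent at C3'.
- Assumption: the target and compounds 16–19 are the (4aS,9aR) series; which enantiomer of the chiral acid delivers this series in step 10 has to be fixed by an initial screen.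
- Design of 11: both nitrogens are sulfonylated (N9 so that the furan oxygen, not nitrogen, acts as the π-donor of the C9a=C4a bond; N1' to deactivate C2'/C3'). C3' stays unsubstituted until the last step so that the bay beside N9 and C9a remains open.

Step 1
Reactants: 1 3-methoxy-4-nitrophenol
Product: 2 4-(benzyloxy)-2-methoxy-1-nitrobenzene
Conditions: BnBr, K2CO3, DMF, rt
Reagents that add atoms: benzyl bromide, BrCc1ccccc1
Why: Williamson etherification of the unhindered phenoxide masks the acidic OH that would quench the Grignard reagent of step 2.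

Step 2
Reactants: 2 4-(benzyloxy)-2-methoxy-1-nitrobenzene
Product: 3 5-(benzyloxy)-7-methoxy-1H-indole
Conditions: CH2=CHMgBr (3.2 equiv), THF, −40 °C; aq. NH4Cl
Reagents that add atoms: vinylmagnesium bromide, C=C[Mg]Br
Why: Bartoli indole synthesis, in which the ortho-methoxy group supplies the ortho substituent the [3,3]-sigmatropic step needs and only one ortho position is free, so OMe must end at C7 and OBn at C5.

Step 3
Reactants: 3 5-(benzyloxy)-7-methoxy-1H-indole
Product: 4 5-(benzyloxy)-7-methoxy-1-tosyl-1H-indole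
Conditions: NaH, TsCl, DMF, 0 °C to rt
Reagents that add atoms: p-toluenesulfonyl chloride, Cc1ccc(S(=O)(=O)Cl)cc1
Why: N-sulfonylation of the indolyl anion switches off C3 so that the phenol ring alone directs the halogenation of step 5.

Step 4
Reactants: 4 5-(benzyloxy)-7-methoxy-1-tosyl-1H-indole
Product: 5 7-methoxy-1-tosyl-1H-indol-5-ol
Conditions: H2 (1 atm), Pd/C, EtOAc/EtOH, rt
Reagents that add atoms: none
Why: Catalytic hydrogenolysis of the benzyl ether leaves the N-sulfonyl indole and the aryl methyl ether untouched at 1 atm.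

Step 5
Reactants: 5 7-methoxy-1-tosyl-1H-indol-5-ol
Product: 6 4-iodo-7-methoxy-1-tosyl-1H-indol-5-ol
Conditions: NIS (1.0 equiv), MeCN, −20 to 0 °C
Reagents that add atoms: N-iodosuccinimide, O=C1CCC(=O)N1I
Why: Phenol-directed electrophilic aromatic iodination should go to C4 (ortho to OH, para to OMe, the α-naphthol-like site of a 5-hydroxyindole) because C6 is flanked by two substituents and the tosylated pyrrole ring is deactivated.

Step 6
Reactants: 6 4-iodo-7-methoxy-1-tosyl-1H-indol-5-ol; 7 1-ethynyl-2-nitrobenzene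
Product: 9 7-methoxy-2-(2-nitrophenyl)-6-tosyl-6H-furo[3,2-e]indole (furan O on indole C5', furan C3 on indole C4', nitrophenyl on the O-bearing furan carbon), via 4-alkynyl-5-hydroxyindole 8 (not isolated)
Conditions: PdCl2(PPh3)2 (5 mol %), copper iodide CuI (10 mol %), Et3N, DMF, 70 °C
Reagents that add atoms: none
Why: Sonogashira coupling of the aryl iodide is followed in the same flask by 5-endo-dig attack of the phenol oxygen on the metal-activated alkyne (benzofuran-forming cycloisomerisation), which puts the nitrophenyl group on the future C4a.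

Step 7
Reactants: 9 7-methoxy-2-(2-nitrophenyl)-6-tosyl-6H-furo[3,2-e]indole
Product: 10 N1'-tosyl flat pentacycle (N9–H)
Conditions: PPh3 (2.5 equiv), o-dichlorobenzene, 180 °C
Reagents that add atoms: none
Why: Cadogan reductive cyclisation, in which PPh3 deoxygenates the nitro group and the nitrene-type nitrogen closes onto the neighbouring furan C3–H, the only C–H in reach, forming the N9–C9a bond without the N-alkylation that trialkyl phosphites can cause.

Step 8
Reactants: 10 N1'-tosyl flat pentacycle (N9–H)
Product: 11 N9,N1'-ditosyl flat pentacycle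
Conditions: NaH, TsCl, DMF, 0 °C to rt
Reagents that add atoms: p-toluenesulfonyl chloride, Cc1ccc(S(=O)(=O)Cl)cc1
Why: N-sulfonylation of the carbazole-like N9 anion installs the acceptor that silences N9 as a donor of the C9a=C4a bond in step 10.

Step 9
Reactants: 12 N-vinylformamide
Product: 13 N-(methoxymethyl)-N-vinylformamide
Conditions: NaH, THF, 0 °C; MOMCl, 0 °C to rt
Reagents that add atoms: chloromethyl methyl ether, COCCl
Why: N-alkylation of the formamide anion with a hard chloromethyl ether gives the N,O-acetal, and the N-vinyl group is inert to base.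

Step 10
Reactants: 11 N9,N1'-ditosyl flat pentacycle; 13 N-(methoxymethyl)-N-vinylformamide
Product: 16 (4aS,9aR)-N2-formyl-3,4-didehydro-N9,N1'-ditosyl hexacycle (ene-formamide C9a–C1H2–N2(CHO)–C3H=C4H–C4a), via N-formyl-N-vinylmethyleneiminium ion 14 (not isolated), via C4a oxocarbenium ion 15 (not isolated)
Conditions: chiral IDPi Brønsted acid (BINOL-derived imidodiphosphorimidate, 5 mol %), 5 Å MS, CHCl3, −40 °C, slow addition of 13 (1.5 equiv); Et3N quench
Reagents that add atoms: none
Why: Proposed new method: the acid protonates the N,O-acetal and expels methanol to give the 2-azonia-diene 14 as an ion pair with the chiral anion; C9a, the β-carbon of the aryl enol ether, adds to the iminium carbon (Mannich-type) to leave the benzylic oxocarbenium ion 15 at C4a, the now neutral enamide captures it through its β-carbon, and loss of H+ from C4 gives the ene-formamide and returns the acid. The closest known reaction types are polar [4+2] cycloadditions of cationic 2-azadienes (N-alkenyl and N-aryl iminium ions, Povarov-type) with electron-rich alkenes and acid-promoted dearomative annulations of indoles and benzofurans, but none is established on a fully substituted heteroaromatic C=C bond. The piperidine ring closes by a 6-endo-trig cyclisation (with respect to the enamide C=C) of C4 onto the C4a oxocarbenium carbon, completing a stepwise [4+2]. C9a is set by the chiral counteranion, which must distinguish the two enantiotopic faces of the flat pentacycle in the first C–C bond formation; C4a then follows from C9a because the three-atom tether can reach the cation only from the same face, the only geometry a propellane allows. The step needs regioselectivity (C1 to C9a, C4 to C4a), site selectivity and facial selectivity: the N9 tosyl group suppresses the enamine-type mode that would send C1 to C4a, the N1' tosyl group deactivates C2'/C3', and slow addition keeps 14 from oligomerising through its own enamide.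

Step 11
Reactants: 16 (4aS,9aR)-N2-formyl-3,4-didehydro-N9,N1'-ditosyl hexacycle
Product: 17 (4aS,9aR)-N2-formyl-N9,N1'-ditosyl hexacycle (saturated piperidine)
Conditions: H2 (1 atm), Pd/C, EtOAc, rt
Reagents that add atoms: none
Why: Heterogeneous hydrogenation of the disubstituted enamide C3=C4 creates no stereocentre and should leave the sulfonamides, the N-sulfonyl indole and the hindered tertiary benzylic ether alone at 1 atm.

Step 12
Reactants: 17 (4aS,9aR)-N2-formyl-N9,N1'-ditosyl hexacycle
Product: 18 (4aS,9aR)-N2-methyl-N9,N1'-ditosyl hexacycle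
Conditions: LiAlH4, THF, 0 °C to rt; aq. NaOH work-up
Reagents that add atoms: none
Why: Hydride reduction of the tertiary formamide to the N-methyl amine is fast at 0 °C, where the sulfonamides and both quaternary centres are not affected.

Step 13
Reactants: 18 (4aS,9aR)-N2-methyl-N9,N1'-ditosyl hexacycle
Product: 19 (4aS,9aR)-N2-methyl hexacycle (N9–H, N1'–H)
Conditions: Mg turnings, MeOH/THF, sonication, rt; aq. NH4Cl
Reagents that add atoms: none
Why: Single-electron reductive desulfonylation (Mg in methanol) cleaves both N–S bonds by electron transfer to the tolylsulfonyl groups, remote from the hindered N9, and offers no pathway for epimerisation.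

Step 14
Reactants: 19 (4aS,9aR)-N2-methyl hexacycle (N9–H, N1'–H)
Product: 20 target, (4aS,9aR)-3'-(dimethylaminomethyl)-N2-methyl hexacycle
Conditions: Me2NH (aq.), CH2O (aq.), AcOH, 0 °C to rt; aq. NaOH
Reagents that add atoms: formaldehyde, C=O; dimethylamine, CNC
Why: Mannich aminomethylation (gramine synthesis) of the N–H indole at C3', its most nucleophilic carbon, while any N-aminomethyl adduct at N1' or N9 is reversible in acetic acid and should funnel to the C-alkylated product.

Compound list
1 | 3-methoxy-4-nitrophenol | COc1cc(O)ccc1[N+](=O)[O-] | starting material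
2 | 4-(benzyloxy)-2-methoxy-1-nitrobenzene | COc1cc(OCc2ccccc2)ccc1[N+](=O)[O-] | intermediate
3 | 5-(benzyloxy)-7-methoxy-1H-indole | COc1cc(OCc2ccccc2)cc2cc[nH]c12 | intermediate
4 | 5-(benzyloxy)-7-methoxy-1-tosyl-1H-indole | COc1cc(OCc2ccccc2)cc2ccn(S(=O)(=O)c3ccc(C)cc3)c12 | intermediate
5 | 7-methoxy-1-tosyl-1H-indol-5-ol | COc1cc(O)cc2ccn(S(=O)(=O)c3ccc(C)cc3)c12 | intermediate
6 | 4-iodo-7-methoxy-1-tosyl-1H-indol-5-ol | COc1cc(O)c(I)c2ccn(S(=O)(=O)c3ccc(C)cc3)c12 | intermediate
7 | 1-ethynyl-2-nitrobenzene | C#Cc1ccccc1[N+](=O)[O-] | starting material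
8 | 7-methoxy-4-[(2-nitrophenyl)ethynyl]-1-tosyl-1H-indol-5-ol | COc1cc(O)c(C#Cc2ccccc2[N+](=O)[O-])c2ccn(S(=O)(=O)c3ccc(C)cc3)c12 | intermediate
9 | 7-methoxy-2-(2-nitrophenyl)-6-tosyl-6H-furo[3,2-e]indole | COc1cc2oc(-c3ccccc3[N+](=O)[O-])cc2c2ccn(S(=O)(=O)c3ccc(C)cc3)c12 | intermediate
10 | N1'-tosyl flat pentacycle (N9–H) | COc1cc2oc3c4ccccc4[nH]c3c2c2ccn(S(=O)(=O)c3ccc(C)cc3)c12 | intermediate
11 | N9,N1'-ditosyl flat pentacycle | COc1cc2oc3c4ccccc4n(S(=O)(=O)c4ccc(C)cc4)c3c2c2ccn(S(=O)(=O)c3ccc(C)cc3)c12 | intermediate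
12 | N-vinylformamide | C=CNC=O | starting material
13 | N-(methoxymethyl)-N-vinylformamide | COCN(C=C)C=O | intermediate
14 | N-formyl-N-vinylmethyleneiminium ion | C=[N+](C=C)C=O | intermediate
15 | (9aR)-C4a oxocarbenium ion (C9a carries CH2–N(CHO)–CH=CH2; cation O5'=C4a) | COc1cc2c(c3ccn(S(=O)(=O)c4ccc(C)cc4)c13)[C@@]1(CN(C=O)C=C)C(=[O+]2)c2ccccc2N1S(=O)(=O)c1ccc(C)cc1 | intermediate
16 | (4aS,9aR)-N2-formyl-3,4-didehydro-N9,N1'-ditosyl hexacycle | COc1cc2c(c3ccn(S(=O)(=O)c4ccc(C)cc4)c13)[C@@]13CN(C=O)C=C[C@]1(O2)c1ccccc1N3S(=O)(=O)c1ccc(C)cc1 | intermediate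
17 | (4aS,9aR)-N2-formyl-N9,N1'-ditosyl hexacycle | COc1cc2c(c3ccn(S(=O)(=O)c4ccc(C)cc4)c13)[C@@]13CN(C=O)CC[C@]1(O2)c1ccccc1N3S(=O)(=O)c1ccc(C)cc1 | intermediate
18 | (4aS,9aR)-N2-methyl-N9,N1'-ditosyl hexacycle | COc1cc2c(c3ccn(S(=O)(=O)c4ccc(C)cc4)c13)[C@@]13CN(C)CC[C@]1(O2)c1ccccc1N3S(=O)(=O)c1ccc(C)cc1 | intermediate
19 | (4aS,9aR)-N2-methyl hexacycle (N9–H, N1'–H) | COc1cc2c(c3cc[nH]c13)[C@@]13CN(C)CC[C@]1(O2)c1ccccc1N3 | intermediate
20 | target, (4aS,9aR)-3'-(dimethylaminomethyl)-N2-methyl hexacycle | COc1cc2c(c3c(CN(C)C)c[nH]c13)[C@@]13CN(C)CC[C@]1(O2)c1ccccc1N3 | target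

Total step count: 14. Longest linear sequence: 13 steps (steps 1–8 and 10–14); step 9 is a one-step side branch.

Steps most likely to fail

Step 10. The first C–C bond may form in the reverse orientation (C1 to C4a) or at an arene C–H site (C6' or C3'). The cation may also oligomerise through its own enamide before it reaches the hindered C9a=C4a bond, or the ion pair may discriminate the two faces poorly. The fallback uses known chemistry, sets out from 6 and returns at 19. Commercial N-methyltryptamine is protected with Boc2O to give tert-butyl methyl[2-(1H-indol-3-yl)ethyl]carbamate F1. C2–H borylation ([Ir(OMe)(cod)]2, 4,4'-di-tert-butyl-2,2'-bipyridine, B2pin2, THF) gives the 2-pinacolboronate F2. Suzuki–Miyaura coupling of F2 with iodophenol 6 (Pd(OAc)2, SPhos, K3PO4, dioxane/water) gives the Boc-protected 2-aryltryptamine F3, and TFA releases the secondary amine F4. Aqueous formaldehyde with camphorsulfonic acid then effects a Pictet–Spengler-type closure: the iminium carbon bonds to the aryl-bearing indole C2 (C9a) and the adjacent phenol captures the benzylic cation at C4a. The tether fixes the orientation, and the product is the racemic N1'-tosyl N2-methyl hexacycle F5. Preparative HPLC on a chiral stationary phase gives the (4aS,9aR) enantiomer F6, and Mg/MeOH removes the tosyl group to give 19.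

Step 5. Iodination may go between the two oxygen substituents (C6) or twice instead of cleanly at C4. The fallback sets out from 1 and returns at 9 by placing the halogen before the indole is built. Bromination of 1 (NBS, MeCN, 0 °C) should go ortho to the hydroxyl and para to the methoxy group, giving 2-bromo-5-methoxy-4-nitrophenol F7. Silylation (TIPSCl, imidazole, DMF) gives the silyl ether F8. The Bartoli reaction (CH2=CHMgBr, THF, −40 °C) gives 4-bromo-7-methoxy-5-(triisopropylsilyloxy)-1H-indole F9, and N-tosylation (NaH, TsCl) gives F10. TBAF at 0 °C frees 4-bromo-7-methoxy-1-tosyl-1H-indol-5-ol F11, the bromo analogue of 6. Coupling and cyclisation of F11 with 7 (Pd(PPh3)4, copper iodide CuI, Et3N, DMF, 80 °C) gives 9.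

Step 14. Aminomethylation may occur at N9 or on the electron-rich aniline ring, or more than once, in competition with the hindered C3'. The fallback sets out from 18 and returns at 20 by keeping N9 sulfonylated while the side chain is added. TBAF (THF, 65 °C) cleaves only the indole sulfonamide, since the indoline arylsulfonamide is inert to fluoride, giving the N9-tosyl N1'–H compound F12. Preformed dimethylmethyleneiminium iodide (MeCN/CH2Cl2, rt) can then react only at C3' and gives the N9-tosyl gramine F13. Mg/MeOH removes the remaining tosyl group to give 20.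

Further compounds
F1 | step 10 | tert-butyl methyl[2-(1H-indol-3-yl)ethyl]carbamate | CN(CCc1c[nH]c2ccccc12)C(=O)OC(C)(C)C
F2 | step 10 | tert-butyl methyl{2-[2-(4,4,5,5-tetramethyl-1,3,2-dioxaborolan-2-yl)-1H-indol-3-yl]ethyl}carbamate | CN(CCc1c(B2OC(C)(C)C(C)(C)O2)[nH]c2ccccc12)C(=O)OC(C)(C)C
F3 | step 10 | tert-butyl {2-[2-(5-hydroxy-7-methoxy-1-tosyl-1H-indol-4-yl)-1H-indol-3-yl]ethyl}(methyl)carbamate | COc1cc(O)c(-c2[nH]c3ccccc3c2CCN(C)C(=O)OC(C)(C)C)c2ccn(S(=O)(=O)c3ccc(C)cc3)c12
F4 | step 10 | 7-methoxy-4-{3-[2-(methylamino)ethyl]-1H-indol-2-yl}-1-tosyl-1H-indol-5-ol | COc1cc(O)c(-c2[nH]c3ccccc3c2CCNC)c2ccn(S(=O)(=O)c3ccc(C)cc3)c12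
F5 | step 10 | racemic N2-methyl-N1'-tosyl hexacycle (N9–H) | COc1cc2c(c3ccn(S(=O)(=O)c4ccc(C)cc4)c13)C13CN(C)CCC1(O2)c1ccccc1N3
F6 | step 10 | (4aS,9aR)-N2-methyl-N1'-tosyl hexacycle (N9–H) | COc1cc2c(c3ccn(S(=O)(=O)c4ccc(C)cc4)c13)[C@@]13CN(C)CC[C@]1(O2)c1ccccc1N3
F7 | step 5 | 2-bromo-5-methoxy-4-nitrophenol | COc1cc(O)c(Br)cc1[N+](=O)[O-]
F8 | step 5 | (2-bromo-5-methoxy-4-nitrophenoxy)triisopropylsilane | COc1cc(O[Si](C(C)C)(C(C)C)C(C)C)c(Br)cc1[N+](=O)[O-]
F9 | step 5 | 4-bromo-7-methoxy-5-(triisopropylsilyloxy)-1H-indole | COc1cc(O[Si](C(C)C)(C(C)C)C(C)C)c(Br)c2cc[nH]c12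
F10 | step 5 | 4-bromo-7-methoxy-1-tosyl-5-(triisopropylsilyloxy)-1H-indole | COc1cc(O[Si](C(C)C)(C(C)C)C(C)C)c(Br)c2ccn(S(=O)(=O)c3ccc(C)cc3)c12
F11 | step 5 | 4-bromo-7-methoxy-1-tosyl-1H-indol-5-ol | COc1cc(O)c(Br)c2ccn(S(=O)(=O)c3ccc(C)cc3)c12
F12 | step 14 | (4aS,9aR)-N2-methyl-N9-tosyl hexacycle (N1'–H) | COc1cc2c(c3cc[nH]c13)[C@@]13CN(C)CC[C@]1(O2)c1ccccc1N3S(=O)(=O)c1ccc(C)cc1
F13 | step 14 | (4aS,9aR)-3'-(dimethylaminomethyl)-N2-methyl-N9-tosyl hexacycle | COc1cc2c(c3c(CN(C)C)c[nH]c13)[C@@]13CN(C)CC[C@]1(O2)c1ccccc1N3S(=O)(=O)c1ccc(C)cc1
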